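**Retrosynthetic overview** (flavanone numbering; the dimethylpyran ring D is O1″–C2″(Me)2–C3″=C4″, fused to ring B at C4′ and C3′)
1. Ring D is opened last: C4″–C3″ and O1″–C2″ are disconnected together, giving salicylaldehyde 17 and alkenylboronic acid 18 (borono-Mannich / o-quinone methide / oxa-6π cascade).
2. Enabling feature: on ring B the phenolic oxygen on C4′ (future O1″) is ortho to the formyl carbon on C3′ (future C4″); this pair binds boron, delivers the alkenyl group and forms the o-quinone methide O=C4′–C3′=C4″–C3″=C2″.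
3. 17 comes from 15 by one acid unmasking (MOM ether, isopropylidene ketal) and one benzylic oxidation.
4. C2–C1′ is disconnected by enantioselective conjugate arylation of chromone 8 with arylboronic acid 14; this sets (2S).
5. The C8 prenyl group comes from an aromatic Claisen rearrangement on the chromone. Ring order: rings A and C bought as 7-hydroxychromone, ring B added with 14, ring D closed in the last step.

Key step: step 9

Remark: the (R)-enantiomer of the pyridine-oxazoline ligand is assumed to deliver the aryl group to the face of C2 that gives (2S), by analogy with simple chromones, where the (S)-ligand is taken to give the (2R)-flavanone.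

**Step 1**
Reactants: 1 7-hydroxy-4H-chromen-4-one; 2 3-chloro-3-methylbut-1-yne
Product: 3 7-[(2-methylbut-3-yn-2-yl)oxy]-4H-chromen-4-one
Conditions: K2CO3, KI (cat.), CuI (cat.), acetone, 56 °C
Reagents that add atoms: 2 3-chloro-3-methylbut-1-yne, C#CC(C)(C)Cl
Why: Copper-assisted Williamson-type O-propargylation of the only phenol should give the tertiary propargyl ether, the masked reverse-prenyl group.

**Step 2**
Reactants: 3 7-[(2-methylbut-3-yn-2-yl)oxy]-4H-chromen-4-one
Product: 4 7-[(2-methylbut-3-en-2-yl)oxy]-4H-chromen-4-one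
Conditions: H2 (1 atm), Pd/CaCO3 poisoned with Pb(OAc)2 (Lindlar catalyst), quinoline, EtOAc, rt
Reagents that add atoms: none
Why: Lindlar semihydrogenation should stop at the terminal alkene, because the poisoned catalyst reduces neither the vinylogous-ester C2=C3 bond nor the product alkene at a useful rate.

**Step 3**
Reactants: 4 7-[(2-methylbut-3-en-2-yl)oxy]-4H-chromen-4-one
Product: 6 7-hydroxy-8-(3-methylbut-2-en-1-yl)-4H-chromen-4-one, via ortho-dienone 5 (not isolated)
Conditions: PhNEt2, 130 °C
Reagents that add atoms: none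
Why: Aromatic Claisen rearrangement ([3,3]-sigmatropic shift, then tautomerisation of 5) should go to C8 and not C6, because the C7–C8 bond has the higher double-bond character in the benzopyranone; the allyl inversion turns the 1,1-dimethylallyl group into the prenyl group.

**Step 4**
Reactants: 6 7-hydroxy-8-(3-methylbut-2-en-1-yl)-4H-chromen-4-one; 7 chloromethyl methyl ether
Product: 8 7-(methoxymethoxy)-8-(3-methylbut-2-en-1-yl)-4H-chromen-4-one
Conditions: MOMCl, i-Pr2NEt, CH2Cl2, 0 °C to rt
Reagents that add atoms: 7 chloromethyl methyl ether, COCCl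
Why: O-alkylation to the MOM ether (Williamson-type) masks the C7 phenol, so that no free hydroxyl sits next to the prenyl alkene during the palladium-catalysed step.

**Step 5**
Reactants: 9 6-bromo-2,2-dimethyl-4H-1,3-benzodioxine; 10 triisopropyl borate; 11 water
Product: 14 (2,2-dimethyl-4H-1,3-benzodioxin-6-yl)boronic acid, via aryllithium 12 (not isolated), via lithium borate 13 (not isolated)
Conditions: n-BuLi, THF, −78 °C; B(Oi-Pr)3, −78 °C to rt; aq. NH4Cl
Reagents that add atoms: 10 triisopropyl borate, CC(C)OB(OC(C)C)OC(C)C; 11 water, O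
Why: Bromine–lithium exchange, electrophilic borylation and hydrolysis should give the boronic acid, while the isopropylidene ketal hides the phenol and the benzylic alcohol from the organolithium.

**Step 6**
Reactants: 8 7-(methoxymethoxy)-8-(3-methylbut-2-en-1-yl)-4H-chromen-4-one; 14 (2,2-dimethyl-4H-1,3-benzodioxin-6-yl)boronic acid
Product: 15 (2S)-2-(2,2-dimethyl-4H-1,3-benzodioxin-6-yl)-7-(methoxymethoxy)-8-(3-methylbut-2-en-1-yl)-2,3-dihydro-4H-chromen-4-one
Conditions: Pd(OCOCF3)2 (5 mol %), (R)-t-BuPyOX (6 mol %), NH4PF6 (30 mol %), H2O (5 equiv), ClCH2CH2Cl, 60 °C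
Reagents that add atoms: 14 (2,2-dimethyl-4H-1,3-benzodioxin-6-yl)boronic acid, OB(O)c1ccc2OC(C)(C)OCc2c1
Why: Enantioselective conjugate addition of an arylboronic acid to a chromone under cationic divalent-palladium/pyridine-oxazoline catalysis (Hayashi–Miyaura-type 1,4-addition) should set C2 as (S), because the tert-butyl group of the (R)-ligand blocks one face of the bound C2=C3 bond and protonolysis of the palladium enolate releases the ketone without ring opening.

**Step 7**
Reactants: 15 (2S)-2-(2,2-dimethyl-4H-1,3-benzodioxin-6-yl)-7-(methoxymethoxy)-8-(3-methylbut-2-en-1-yl)-2,3-dihydro-4H-chromen-4-one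
Product: 16 (2S)-7-hydroxy-2-[4-hydroxy-3-(hydroxymethyl)phenyl]-8-(3-methylbut-2-en-1-yl)-2,3-dihydro-4H-chromen-4-one
Conditions: 2 M HCl (aq), THF, 45 °C
Reagents that add atoms: none
Why: Acid-catalysed acetal hydrolysis should remove the MOM ether and the isopropylidene ketal in one operation, in an alcohol-free medium that does not solvolyse the o-hydroxybenzyl alcohol and does not open the chromanone ring, so C2 is kept.

**Step 8**
Reactants: 16 (2S)-7-hydroxy-2-[4-hydroxy-3-(hydroxymethyl)phenyl]-8-(3-methylbut-2-en-1-yl)-2,3-dihydro-4H-chromen-4-one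
Product: 17 2-hydroxy-5-[(2S)-7-hydroxy-8-(3-methylbut-2-en-1-yl)-4-oxo-3,4-dihydro-2H-chromen-2-yl]benzaldehyde
Conditions: MnO2 (activated, excess), EtOAc, rt
Reagents that add atoms: none
Why: Chemoselective benzylic oxidation with MnO2 should convert only the o-hydroxybenzyl alcohol into the aldehyde and leave the phenols, the ketone, the prenyl group and C2 untouched.

**Step 9**
Reactants: 17 2-hydroxy-5-[(2S)-7-hydroxy-8-(3-methylbut-2-en-1-yl)-4-oxo-3,4-dihydro-2H-chromen-2-yl]benzaldehyde; 18 (2-methylprop-1-en-1-yl)boronic acid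
Product: 21 (2S)-2-(2,2-dimethyl-2H-chromen-6-yl)-7-hydroxy-8-(3-methylbut-2-en-1-yl)-2,3-dihydro-4H-chromen-4-one (target CNP0156801.1), via amine adduct 19 (not isolated), via o-quinone methide 20 (not isolated)
Conditions: 18 (1.5 equiv), Bn2NH (20 mol %), 1,4-dioxane, 90 °C
Reagents that add atoms: 18 (2-methylprop-1-en-1-yl)boronic acid, CC(C)=CB(O)O
Why: Dibenzylamine condenses with the ring B formyl group to an iminium ion, the neighbouring phenolic oxygen binds 18 as a tetracoordinate boronate, and the alkenyl group migrates through its boron-bearing carbon to the iminium carbon (Petasis borono-Mannich reaction), which forms the C4″–C3″ bond and gives amine 19. At 90 °C the phenol expels the amine from 19 to give o-quinone methide 20 (O=C4′–C3′=C4″–C3″=C2″), which closes the O1″–C2″ bond and makes C3″=C4″ the ring D alkene by a thermal disrotatory oxa-6π electrocyclisation (formally a 6-endo closure) driven by the return of ring B to aromaticity; the amine is released again and is needed only in catalytic amount. The closest known reaction type is the amine-catalysed condensation of salicylaldehydes with alkenylboronic acids to 2H-chromenes. No new stereocentre arises, because C2″ carries two methyl groups and the aminated carbon of 19 becomes the sp2 carbon C4″. The step needs site selectivity for the formyl group over the C4 ketone and the ring A phenol, which the ortho-hydroxy aldehyde pair secures because only there can a boronate deliver the alkenyl group intramolecularly, and it needs ipso transfer of the alkenyl group so that the dimethyl-bearing carbon ends on O1″, which the boron–carbon bond secures. It also needs C2 of ring C to keep its configuration, which the weakly basic substoichiometric amine and the acidic C7 phenol (its phenoxide disfavours enolisation and ring opening) should secure.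

**Compound list**
1 | 7-hydroxy-4H-chromen-4-one | O=c1ccoc2cc(O)ccc12 | starting material
2 | 3-chloro-3-methylbut-1-yne | C#CC(C)(C)Cl | starting material
3 | 7-[(2-methylbut-3-yn-2-yl)oxy]-4H-chromen-4-one | O=c1ccoc2cc(OC(C)(C)C#C)ccc12 | intermediate
4 | 7-[(2-methylbut-3-en-2-yl)oxy]-4H-chromen-4-one | O=c1ccoc2cc(OC(C)(C)C=C)ccc12 | intermediate
5 | 8-(3-methylbut-2-en-1-yl)-8H-chromene-4,7-dione (ortho-dienone, not isolated) | CC(C)=CCC1C(=O)C=CC2=C1OC=CC2=O | intermediate
6 | 7-hydroxy-8-(3-methylbut-2-en-1-yl)-4H-chromen-4-one | CC(C)=CCc1c(O)ccc2c(=O)ccoc12 | intermediate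
7 | chloromethyl methyl ether | COCCl | starting material
8 | 7-(methoxymethoxy)-8-(3-methylbut-2-en-1-yl)-4H-chromen-4-one | CC(C)=CCc1c(OCOC)ccc2c(=O)ccoc12 | intermediate
9 | 6-bromo-2,2-dimethyl-4H-1,3-benzodioxine | CC1(C)OCc2cc(Br)ccc2O1 | starting material
10 | triisopropyl borate | CC(C)OB(OC(C)C)OC(C)C | starting material
11 | water | O | starting material
12 | (2,2-dimethyl-4H-1,3-benzodioxin-6-yl)lithium (not isolated) | [Li]c1ccc2OC(C)(C)OCc2c1 | intermediate
13 | lithium (2,2-dimethyl-4H-1,3-benzodioxin-6-yl)tri(propan-2-yloxy)borate (not isolated) | [Li+].CC(C)O[B-](OC(C)C)(OC(C)C)c1ccc2OC(C)(C)OCc2c1 | intermediate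
14 | (2,2-dimethyl-4H-1,3-benzodioxin-6-yl)boronic acid | OB(O)c1ccc2OC(C)(C)OCc2c1 | intermediate
15 | (2S)-2-(2,2-dimethyl-4H-1,3-benzodioxin-6-yl)-7-(methoxymethoxy)-8-(3-methylbut-2-en-1-yl)-2,3-dihydro-4H-chromen-4-one | CC(C)=CCc1c(OCOC)ccc2c1O[C@H](c1ccc3OC(C)(C)OCc3c1)CC2=O | intermediate
16 | (2S)-7-hydroxy-2-[4-hydroxy-3-(hydroxymethyl)phenyl]-8-(3-methylbut-2-en-1-yl)-2,3-dihydro-4H-chromen-4-one | CC(C)=CCc1c(O)ccc2c1O[C@H](c1ccc(O)c(CO)c1)CC2=O | intermediate
17 | 2-hydroxy-5-[(2S)-7-hydroxy-8-(3-methylbut-2-en-1-yl)-4-oxo-3,4-dihydro-2H-chromen-2-yl]benzaldehyde | CC(C)=CCc1c(O)ccc2c1O[C@H](c1ccc(O)c(C=O)c1)CC2=O | intermediate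
18 | (2-methylprop-1-en-1-yl)boronic acid | CC(C)=CB(O)O | starting material
19 | (2S)-2-{3-[1-(dibenzylamino)-3-methylbut-2-en-1-yl]-4-hydroxyphenyl}-7-hydroxy-8-(3-methylbut-2-en-1-yl)-2,3-dihydro-4H-chromen-4-one (both epimers at the amino carbon, not isolated) | CC(C)=CCc1c(O)ccc2c1O[C@H](c1ccc(O)c(C(C=C(C)C)N(Cc3ccccc3)Cc3ccccc3)c1)CC2=O | intermediate
20 | (2S)-7-hydroxy-8-(3-methylbut-2-en-1-yl)-2-[3-(3-methylbut-2-en-1-ylidene)-4-oxocyclohexa-1,5-dien-1-yl]-2,3-dihydro-4H-chromen-4-one (o-quinone methide, not isolated) | CC(C)=CCc1c(O)ccc2c1O[C@H](C1=CC(=CC=C(C)C)C(=O)C=C1)CC2=O | intermediate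
21 | (2S)-2-(2,2-dimethyl-2H-chromen-6-yl)-7-hydroxy-8-(3-methylbut-2-en-1-yl)-2,3-dihydro-4H-chromen-4-one | CC(C)=CCc1c(O)ccc2c1O[C@H](c1ccc3c(c1)C=CC(C)(C)O3)CC2=O | target

**Totals**
Total step count: 9. Longest linear sequence: 8 steps (steps 1, 2, 3, 4, 6, 7, 8, 9).

**Steps most likely to fail**

Step 9. What may go wrong: loss of configurational purity at C2 through amine-promoted ring opening and reclosure of the chromanone (retro-oxa-Michael) at 90 °C, and slow alkenyl transfer from the β,β-disubstituted boronic acid. The fallback builds ring D before the stereocentre exists and sets out from 8 and 18. Purchased 5-bromo-2-hydroxybenzaldehyde F1 is condensed with 18 and Bn2NH in 1,4-dioxane at 90 °C to give 6-bromo-2,2-dimethyl-2H-chromene F2. Bromine–lithium exchange (n-BuLi, THF, −78 °C), borylation with 10 and aqueous NH4Cl work-up give (2,2-dimethyl-2H-chromen-6-yl)boronic acid F3. Conjugate addition of F3 to 8 under the conditions of step 6 gives (2S)-2-(2,2-dimethyl-2H-chromen-6-yl)-7-(methoxymethoxy)-8-(3-methylbut-2-en-1-yl)-2,3-dihydro-4H-chromen-4-one F4. Brief treatment with 2 M HCl in THF removes the MOM group, and the route is rejoined at 21.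

Step 6. What may go wrong: slow insertion of the electron-rich, 8-substituted chromone into the aryl–palladium bond with competing protodeboronation of the electron-rich boronic acid, and incomplete facial selectivity. The fallback is a chalcone route with resolution and sets out from 8 and 9. Aqueous NaOH in EtOH at reflux opens chromone 8 with loss of formate to give 1-[2-hydroxy-4-(methoxymethoxy)-3-(3-methylbut-2-en-1-yl)phenyl]ethan-1-one F5. Bromide 9 is lithiated (n-BuLi, THF, −78 °C) and formylated with DMF to give 2,2-dimethyl-4H-1,3-benzodioxine-6-carbaldehyde F6. Claisen–Schmidt condensation of F5 with F6 (KOH, EtOH, rt) gives (E)-3-(2,2-dimethyl-4H-1,3-benzodioxin-6-yl)-1-[2-hydroxy-4-(methoxymethoxy)-3-(3-methylbut-2-en-1-yl)phenyl]prop-2-en-1-one F7. Oxa-Michael cyclisation (NaOAc, EtOH, reflux) gives racemic 2-(2,2-dimethyl-4H-1,3-benzodioxin-6-yl)-7-(methoxymethoxy)-8-(3-methylbut-2-en-1-yl)-2,3-dihydro-4H-chromen-4-one F8. Preparative chromatography on a chiral stationary phase delivers the (2S)-enantiomer, and the route is rejoined at 15; the unwanted enantiomer can be re-equilibrated with base through F7.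

Step 7. What may go wrong: acid-catalysed addition of the freed C7 hydroxyl to the prenyl double bond (chroman formation), and ionisation of the o-hydroxybenzyl alcohol to a benzylic cation while the slower MOM cleavage is still running. The fallback changes the protecting-group plan so that the C7 oxygen is freed by fluoride and only the fast ketal hydrolysis needs weak acid; it sets out from 6. Silylation (i-Pr3SiCl, imidazole, DMF) gives 8-(3-methylbut-2-en-1-yl)-7-[(triisopropylsilyl)oxy]-4H-chromen-4-one F9. Conjugate addition of 14 under the conditions of step 6 gives (2S)-2-(2,2-dimethyl-4H-1,3-benzodioxin-6-yl)-8-(3-methylbut-2-en-1-yl)-7-[(triisopropylsilyl)oxy]-2,3-dihydro-4H-chromen-4-one F10. Desilylation with n-Bu4NF buffered with AcOH in THF at 0 °C gives (2S)-2-(2,2-dimethyl-4H-1,3-benzodioxin-6-yl)-7-hydroxy-8-(3-methylbut-2-en-1-yl)-2,3-dihydro-4H-chromen-4-one F11. Hydrolysis of the ketal in AcOH/H2O 4:1 at 45 °C rejoins the route at 16.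

**Further compounds**
F1 | step 9 | 5-bromo-2-hydroxybenzaldehyde (purchased input of the fallback) | O=Cc1cc(Br)ccc1O
F2 | step 9 | 6-bromo-2,2-dimethyl-2H-chromene | CC1(C)C=Cc2cc(Br)ccc2O1
F3 | step 9 | (2,2-dimethyl-2H-chromen-6-yl)boronic acid | CC1(C)C=Cc2cc(B(O)O)ccc2O1
F4 | step 9 | (2S)-2-(2,2-dimethyl-2H-chromen-6-yl)-7-(methoxymethoxy)-8-(3-methylbut-2-en-1-yl)-2,3-dihydro-4H-chromen-4-one | CC(C)=CCc1c(OCOC)ccc2c1O[C@H](c1ccc3c(c1)C=CC(C)(C)O3)CC2=O
F5 | step 6 | 1-[2-hydroxy-4-(methoxymethoxy)-3-(3-methylbut-2-en-1-yl)phenyl]ethan-1-one | CC(=O)c1ccc(OCOC)c(CC=C(C)C)c1O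
F6 | step 6 | 2,2-dimethyl-4H-1,3-benzodioxine-6-carbaldehyde | CC1(C)OCc2cc(C=O)ccc2O1
F7 | step 6 | (E)-3-(2,2-dimethyl-4H-1,3-benzodioxin-6-yl)-1-[2-hydroxy-4-(methoxymethoxy)-3-(3-methylbut-2-en-1-yl)phenyl]prop-2-en-1-one | CC(C)=CCc1c(OCOC)ccc(C(=O)/C=C/c2ccc3OC(C)(C)OCc3c2)c1O
F8 | step 6 | racemic 2-(2,2-dimethyl-4H-1,3-benzodioxin-6-yl)-7-(methoxymethoxy)-8-(3-methylbut-2-en-1-yl)-2,3-dihydro-4H-chromen-4-one | CC(C)=CCc1c(OCOC)ccc2c1OC(c1ccc3OC(C)(C)OCc3c1)CC2=O
F9 | step 7 | 8-(3-methylbut-2-en-1-yl)-7-[(triisopropylsilyl)oxy]-4H-chromen-4-one | CC(C)=CCc1c(O[Si](C(C)C)(C(C)C)C(C)C)ccc2c(=O)ccoc12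
F10 | step 7 | (2S)-2-(2,2-dimethyl-4H-1,3-benzodioxin-6-yl)-8-(3-methylbut-2-en-1-yl)-7-[(triisopropylsilyl)oxy]-2,3-dihydro-4H-chromen-4-one | CC(C)=CCc1c(O[Si](C(C)C)(C(C)C)C(C)C)ccc2c1O[C@H](c1ccc3OC(C)(C)OCc3c1)CC2=O
F11 | step 7 | (2S)-2-(2,2-dimethyl-4H-1,3-benzodioxin-6-yl)-7-hydroxy-8-(3-methylbut-2-en-1-yl)-2,3-dihydro-4H-chromen-4-one | CC(C)=CCc1c(O)ccc2c1O[C@H](c1ccc3OC(C)(C)OCc3c1)CC2=O
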